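**Equal shares.** South-west holds 7.79 times the catalyst of north-west and, at 4.00 min, 8.47 times its target. Use that near-equality as the zero of your scale: the case in which each catalyst does the same work whatever the loading. Its measure is the turnover count (turnover number), the target made per catalyst charged, both as fractions of the substrate charged. At that time north-west, south and south-west read 7.50, 10.7 and 8.15, with a mean of 8.77.

| flask | substrate | partner | catalyst | remark | time |
|---|---|---|---|---|---|
| north-west | 0.018 M | 1.8 equiv (fed, over 6.0 min) | 0.68 mol% | run made earlier; the fed solution adds 0.25 times the starting volume |  |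
| south | 0.018 M | 1.8 equiv (fed, over 6.0 min) | 1.8 mol% | run made earlier; the fed solution adds 0.25 times the starting volume |  |
| south-west | 0.018 M | 1.8 equiv (fed, over 6.0 min) | 5.3 mol% | run made earlier; the fed solution adds 0.25 times the starting volume |  |
| spring | 0.018 M | 2.70 equiv (fed, over 6.0 min) | 0.6 mol% | the fed solution adds 0.25 times the starting volume | 6.0 min |
| dawn | 0.018 M | 1.80 equiv (fed, over 6.0 min) | 2 mol% | the fed solution adds 0.25 times the starting volume | 6.0 min |
| noon | 0.050 M | 0.590 equiv (fed, over 6.0 min) | 2 mol% | the fed solution adds 0.25 times the starting volume | 6.0 min |
| winter | 0.018 M | 7.20 equiv (fed, over 6.0 min) | 6 mol% | the fed solution adds 0.25 times the starting volume | 6.0 min |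
| dusk | 0.010 M | 1.80 equiv (fed, over 2.0 min) | 2 mol% | the fed solution adds 0.25 times the starting volume | 6.0 min |
| summer | 0.018 M | 5.40 equiv (fed, over 6.0 min) | 2 mol% | the fed solution adds 0.25 times the starting volume | 6.0 min |

| north-west: time / min | north-west: target / % | south: time / min | south: target / % | south-west: time / min | south-west: target / % |
|---|---|---|---|---|---|
| 0.833 | 0.5 | 0.333 | 0.7 | 0.833 | 6.1 |
| 1.50 | 0.2 | 0.667 | 0.8 | 1.50 | 14.0 |
| 2.50 | 2.4 | 1.33 | 1.0 | 2.50 | 29.1 |
| 3.00 | 2.7 | 2.00 | 3.7 | 3.00 | 33.0 |
| 4.00 | 5.1 | 4.00 | 19.2 | 4.00 | 43.2 |

(readings scatter by 1 percentage point)

- every charge counts on the volume at the start, and the solution that is fed holds the whole dose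

1. all flasks from highest to lowest amount of target, in percent of the substrate charged, at 6.0 min (spring / dawn / noon / winter / dusk / summer)
2. the amount of target, in percent of the substrate charged of the flask you put first, at 6.0 min
3. the amount of target, in percent of the substrate charged of the flask you put last, at 6.0 min

**The asked time.** From its reading at 1.50 min to 4.00 min, south-west's target grows 3.09 times while time grows 2.67 times, nearly in step. North-west and south rise steeper than time, towards its square. My reckoning therefore takes the mean of the two growth laws, a factor of 1.88, which gives 16.4 as the turnover count at the asked time. That count was read with the partner and substrate strength of these runs held fixed, and below I carry it unchanged to winter and spring, whose partner charges differ.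

**The time ladder.** At this count one turnover takes 0.365 min on average, far shorter than the feed of 6.0 min. The next rung is the time a flask needs to work through its whole charge. At this count winter is reckoned to need 6.08 min, about the length of its feed. Dawn is reckoned to need 18.2 min and spring 60.8 min, both longer than the feed.

**My reckoning.** Count times loading gives winter 98.7 %, nearly all of its charge, then dawn 32.9 % and spring 9.87 %. The count can't separate the flasks that share dawn's loading, so I judge those by their other settings. Summer, with 5.40 equiv of partner, goes above dawn. Noon, with more substrate but 0.590 equiv of partner, goes below it, and dusk, the most dilute and fed over 2.0 min, goes lower still. Winter comes first and spring last.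

**The forecast.** It reads winter > summer > noon > dawn > dusk > spring, with 96 % for winter and 11 % for spring, so it sets noon above dawn where I do not, and it warns: “Noon versus dawn and dusk versus spring are close calls.”

**The flask.** The order is winter > summer > dawn > noon > dusk > spring, with winter at 51.8 % and spring at 10.5 %.

    substrate + catalyst → catalyst + intermediate (k = 870 L mol⁻¹ min⁻¹)
    partner + catalyst + intermediate → catalyst + target (k = 88000 L² mol⁻² min⁻¹)
    partner → decomposed reagent (k = 0.110 min⁻¹)
    substrate + target → side product (k = 1.80 L mol⁻¹ min⁻¹)
    target ⇌ isomer of the product (K = 1.00, k = 0.370 min⁻¹)

At 6.00 min winter holds 46.1 % of isomer of the product beside its target. Winter's count comes to 8.63, about half of the reckoned 16.4, while spring's comes to 17.4. The neighbour of spring charged with 2.4 mol% of catalyst is reckoned by the count at 39.4 %, and it holds 43.3 % of target.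

The numbers in the tables are calculated for substances that don't exist, and the scatter is random.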